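**Plan**
1. Atom labels used below: C1 ketone, C2=C3(CH3), C4 and C11 (cyclobutane CH next to C3 and C1), C5 (cyclobutane CH), C6 (CMe2), C7 and C8 (angelate carbinols), C9 (CHOH), C10 (C–CH3). The cyclobutane is C4–C5–C11–C10 and the seven-membered ring is C5–C6–C7–C8–C9–C10–C11.
2. Retrosynthesis: the esters, the 9-OH and the C2=C3 bond are taken back to hydroxy diketone 20 (C1=O, C8=O). Then C10–C11 and C8–C9 are cut and C8–C11 is re-joined, which gives the hydrindane enol ether 17. Ring C8–C11 is cut next (Claisen), then C2–C3 and C4–C5 (Diels–Alder), leaving a chain from (S)-pantolactone.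
3. Forward order of rings: six-membered ring (Diels–Alder), cyclopentane C11–C5–C6–C7–C8 (Claisen), temporary seven-membered disiloxane ring (O7 to enol O8), then photocycloaddition (cyclobutane) and opening of the cyclopentane to the cycloheptane.
4. Enabling feature: C1=O and the C8 oxygen are 1,3-related through C11 (a β-diketone enol once C8 is a ketone), and C9–C10 is a two-carbon alkene unit whose C10 hangs on C4, two bonds from C11. Enol plus alkene therefore close the cyclobutane and, after cleavage of C8–C11, the seven-membered ring.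
5. Stereochemistry: C7 from (S)-pantolactone; C4 and C5 (and transient C3) from the catalyst-controlled endo Diels–Alder; C10 and C11 from the C5–C4 tether in the photocycloaddition.
6. C9 is set by Rubottom oxidation anti to the C7 silyl ether, and C8 by hydride delivery directed by the C7 hydroxyl.

Key step: step 9

Assumption: (S)-pantolactone and both antipodes of the oxazaborolidine catalyst are purchased; the antipode used in step 5 is chosen so that α-C–H···O binding exposes the required diene face. The target is taken as drawn (both esters Z, angelates).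

Step 1
Reactants: 1 (S)-pantolactone; 2 N,O-dimethylhydroxylamine hydrochloride
Product: 3 (2S)-2,4-dihydroxy-N-methoxy-N,3,3-trimethylbutanamide
Conditions: i-PrMgCl, THF, −15 → 0 °C
Reagents that add atoms: N,O-dimethylhydroxylamine hydrochloride (CNOC.Cl)
Why: Magnesium-amide aminolysis of the γ-lactone (Weinreb amide formation) should open the ring without touching C7, whose S configuration is carried from 1.

Step 2
Reactants: 3 (2S)-2,4-dihydroxy-N-methoxy-N,3,3-trimethylbutanamide
Product: 4 (2S)-2-hydroxy-N-methoxy-N,3,3-trimethyl-4-oxobutanamide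
Conditions: TEMPO (cat.), PhI(OAc)2, CH2Cl2, rt
Reagents that add atoms: none
Why: The TEMPO/PhI(OAc)2 oxidation is selective for the primary alcohol over the secondary α-hydroxy amide, and the α-quaternary aldehyde cannot epimerize.

Step 3
Reactants: 4 (2S)-2-hydroxy-N-methoxy-N,3,3-trimethyl-4-oxobutanamide; 5 1-(triphenylphosphoranylidene)propan-2-one
Product: 6 (2S,4E)-2-hydroxy-N-methoxy-N,3,3-trimethyl-6-oxohept-4-enamide
Conditions: toluene, 80 °C
Reagents that add atoms: 1-(triphenylphosphoranylidene)propan-2-one (CC(=O)C=P(c1ccccc1)(c1ccccc1)c1ccccc1)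
Why: Wittig olefination with a stabilized ylide should give the E-enone under neutral conditions that avoid retro-aldol cleavage of the β-hydroxy aldehyde.

Step 4
Reactants: 6 (2S,4E)-2-hydroxy-N-methoxy-N,3,3-trimethyl-6-oxohept-4-enamide; 7 tert-butyldimethylsilyl trifluoromethanesulfonate
Product: 8 (2S,4E)-2,6-bis(tert-butyldimethylsilyloxy)-N-methoxy-N,3,3-trimethylhepta-4,6-dienamide
Conditions: Et3N, CH2Cl2, −78 → 0 °C
Reagents that add atoms: tert-butyldimethylsilyl trifluoromethanesulfonate (CC(C)(C)[Si](C)(C)OS(=O)(=O)C(F)(F)F)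
Why: Soft enolization of the methyl ketone can only give the 2-siloxy-1,3-diene (the γ-carbon is quaternary), and the C7 hydroxyl is silylated in the same operation.

Step 5
Reactants: 8 (2S,4E)-2,6-bis(tert-butyldimethylsilyloxy)-N-methoxy-N,3,3-trimethylhepta-4,6-dienamide; 9 (E)-pent-3-en-2-one
Product: 10 (2S)-3-[(1R,5R,6S)-6-acetyl-3-(tert-butyldimethylsilyloxy)-5-methylcyclohex-2-en-1-yl]-2-(tert-butyldimethylsilyloxy)-N-methoxy-N,3-dimethylbutanamide (acetyl cis to the side chain, trans to the ring methyl)
Conditions: 1-(o-tolyl)-3,3-diphenyl-hexahydropyrrolo[1,2-c][1,3,2]oxazaborole·HNTf2 (20 mol %, of the sense that gives 10), CH2Cl2, −78 → −40 °C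
Reagents that add atoms: (E)-pent-3-en-2-one (C/C=C/C(C)=O)
Why: Lewis-acid-catalysed Diels–Alder reaction in which the diene CH2 (C2) bonds to the β-carbon (C3) and C5 to C4, the endo transition state places the acetyl group cis to the C5 side chain and trans to the C3 methyl, and the chiral oxazaborolidinium ion selects the diene face, so C4 and C5 are set relative to C7 by the catalyst.

Step 6
Reactants: 10 Diels–Alder adduct (methyl ketone); 11 dibromomethane
Product: 12 (2S)-2-(tert-butyldimethylsilyloxy)-3-[(1S,5R,6S)-3-(tert-butyldimethylsilyloxy)-5-methyl-6-(prop-1-en-2-yl)cyclohex-2-en-1-yl]-N-methoxy-N,3-dimethylbutanamide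
Conditions: Zn, CH2Br2, TiCl4 (pre-formed reagent), THF/CH2Cl2, 0 °C → rt
Reagents that add atoms: dibromomethane (BrCBr)
Why: Takai–Lombardo methylenation is non-basic, so the epimerizable C4 (α to the ketone, cis to the C5 side chain) should be preserved, and the amide and silyl enol ether are left alone.

Step 7
Reactants: 12 isopropenyl silyl enol ether
Product: 15 2-hydroxy-3,3,5-trimethyl-4-(prop-1-en-2-yl)hexahydroindene-1,7-dione (enol form; hydroxyl cis to the C3a–C4 ring bond, isopropenyl cis to C3 and trans to the 5-methyl), via ammonium enolate 13 (not isolated), via silyl-protected diketone 14 (not isolated)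
Conditions: Bu4NF (3.5 equiv), THF, 0 °C → rt; aq. NH4Cl
Reagents that add atoms: none
Why: Fluoride unmasks the regiodefined enolate at C11, which should acylate the Weinreb amide intramolecularly (5-exo-trig Claisen/Dieckmann-type condensation) to the β-diketone, and excess fluoride removes the C7 silyl ether while the β-diketonate protects C7 from enolization.

Step 8
Reactants: 15 hydroxy β-diketone; 16 1,3-dichloro-1,1,3,3-tetraisopropyldisiloxane
Product: 17 hydrindenone in which O7 and the enol oxygen on C8 are joined by the tetraisopropyldisiloxane bridge (C8=C11 enol ether conjugated with C1=O)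
Conditions: imidazole, DMF, 0 °C → rt
Reagents that add atoms: 1,3-dichloro-1,1,3,3-tetraisopropyldisiloxane (CC(C)[Si](Cl)(C(C)C)O[Si](Cl)(C(C)C)C(C)C)
Why: Silylation of the C7 hydroxyl and of the neighbouring enol oxygen closes a seven-membered disiloxane ring (an O1-silylated isomer would need a nine-membered ring and should return by 1,5-silyl shift), which fixes the enol on C8=C11.

Step 9
Reactants: 17 disiloxane-bridged enol ether
Product: 20 7-hydroxy diketone with the full tricyclic skeleton (C1=O, C8=O, 7-OH on the C4 face, C3 methyl saturated), via photoadduct 18 (not isolated), via cyclobutanediol 19 (not isolated)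
Conditions: hν (350 nm, Pyrex), MeCN (0.005 M, degassed), 0 °C; then Bu4NF, THF/MeOH, 0 → 25 °C; aq. NH4Cl
Reagents that add atoms: none
Why: Excitation of the β-siloxy enone C8=C11–C1=O (triplet) should be followed by bonding of C8 to the CH2 terminus C9 and collapse of the 1,4-biradical (C10/C11) to the bicyclo[2.2.0]hexane 18, after which fluoride frees the cyclobutanol and the C8–C11 bond is cleaved in retro-aldol fashion; the closest known reaction type is the intramolecular de Mayo reaction (enol-derivative [2+2] photocycloaddition, then retro-aldol). The C8–C9 bond closes a six-membered ring in the 6-endo mode, the C10–C11 bond closes the cyclobutane C4–C5–C11–C10 by radical recombination (4-exo seen from C11), and the cleavage turns the cyclopentane C11–C5–C6–C7–C8 into the cycloheptane by inserting C9 and C10. C10 and C11 are set by the two-atom tether C5–C4, which lets the alkene reach the enol only from the face that carries C4, so the cyclobutane is cis-fused, the C10 methyl points away from the C6–C9 bridge and the proton arrives at C11 in the only position the bicyclo[3.1.1] frame allows. The step needs 1,6- instead of 1,5-closure and reaction of the C8 enol instead of a C1 enol: the first rests on the methyl group at the internal alkene carbon C10 and the fully substituted C8, which penalize a C8–C10 bond and favour the tertiary radical at C10, the second on the disiloxane ring. The carbanion developing at C11 lies in the plane of C1=O and is not an enolate, so the opening is paid for by the strain of the bicyclo[2.2.0]hexane and by protonation from methanol.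

Step 10
Reactants: 20 7-hydroxy diketone; 21 triethylsilyl trifluoromethanesulfonate
Product: 22 7-(triethylsilyloxy) diketone
Conditions: 2,6-lutidine, CH2Cl2, −78 °C
Reagents that add atoms: triethylsilyl trifluoromethanesulfonate (CC[Si](CC)(CC)OS(=O)(=O)C(F)(F)F)
Why: Silyl triflate protection of the hindered secondary alcohol, needed because the oxidant of the next step would attack it.

Step 11
Reactants: 22 7-(triethylsilyloxy) diketone
Product: 23 7-(triethylsilyloxy) enone ketone (C1(=O)–C2=C3(CH3), C8=O)
Conditions: IBX, 4-methoxypyridine N-oxide, DMSO, 25 °C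
Reagents that add atoms: none
Why: IBX dehydrogenation can act only at C1 towards C2–C3, because C11 is a bridgehead and the C8 ketone has no β-hydrogen (C6 and C10 are quaternary), and the C3 stereocentre is removed.

Step 12
Reactants: 23 7-(triethylsilyloxy) enone ketone; 7 tert-butyldimethylsilyl trifluoromethanesulfonate; 24 3-chloroperoxybenzoic acid
Product: 26 9-(tert-butyldimethylsilyloxy)-7-(triethylsilyloxy) enone ketone (9-O trans to 7-O), via silyl enol ether 25 (not isolated)
Conditions: LiN(SiMe3)2, THF, −78 °C; TBSOTf; then mCPBA, NaHCO3, CH2Cl2, −20 → 0 °C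
Reagents that add atoms: tert-butyldimethylsilyl trifluoromethanesulfonate (CC(C)(C)[Si](C)(C)OS(=O)(=O)C(F)(F)F); 3-chloroperoxybenzoic acid (O=C(OO)c1cccc(Cl)c1)
Why: Kinetic deprotonation should occur at C9 (the enone has no accessible α′-hydrogen, C7 is hindered and oxygenated), and in the Rubottom oxidation the peracid adds to the enol ether face opposite the allylic C7 silyl ether, which places the C9 oxygen trans to O7, the silyl group migrating to the new oxygen.

Step 13
Reactants: 26 bis-silyl ether
Product: 27 7-hydroxy-9-(tert-butyldimethylsilyloxy) enone ketone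
Conditions: PPTS, MeOH/CH2Cl2, 0 °C → rt
Reagents that add atoms: none
Why: Acid-catalysed methanolysis removes the triethylsilyl ether selectively in the presence of the tert-butyldimethylsilyl ether.

Step 14
Reactants: 27 7-hydroxy-9-(tert-butyldimethylsilyloxy) enone ketone
Product: 28 7,8-diol (7,8-trans, 8,9-cis), 9-O-silyl enone
Conditions: Me4NBH(OAc)3, MeCN/AcOH, −30 °C
Reagents that add atoms: none
Why: Hydroxyl-directed reduction (Evans–Saksena): the acetoxyborohydride bound to O7 delivers hydride to C8 from the O7 face, giving the 7,8-trans diol with the C8 hydroxyl cis to the C9 oxygen, and the enone is not reduced by this reagent.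

Step 15
Reactants: 28 7,8-diol; 29 angelic acid
Product: 30 7,8-di-O-angeloyl-9-O-(tert-butyldimethylsilyl) enone
Conditions: 2,4,6-Cl3C6H2COCl, Et3N, toluene, rt; then 28, 75 °C
Reagents that add atoms: angelic acid (C/C=C(/C)C(=O)O)
Why: Yamaguchi-type acylation with the preformed mixed anhydride, run without DMAP to avoid Z→E isomerization, should esterify both free hydroxyls while O9 stays silylated.

Step 16
Reactants: 30 di-O-angeloyl silyl ether
Product: 31 target CNP0256888.1
Conditions: HF·pyridine, THF, 0 °C → rt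
Reagents that add atoms: none
Why: Desilylation under mildly acidic fluoride conditions should avoid acyl migration from O8 to O9 and leave the enone and the Z-enoates untouched.

**Compound list**
1 | (S)-pantolactone | CC1(C)COC(=O)[C@H]1O | starting material
2 | N,O-dimethylhydroxylamine hydrochloride | CNOC.Cl | starting material
3 | (2S)-2,4-dihydroxy-N-methoxy-N,3,3-trimethylbutanamide | CON(C)C(=O)[C@@H](O)C(C)(C)CO | intermediate
4 | (2S)-2-hydroxy-N-methoxy-N,3,3-trimethyl-4-oxobutanamide | CON(C)C(=O)[C@@H](O)C(C)(C)C=O | intermediate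
5 | 1-(triphenylphosphoranylidene)propan-2-one | CC(=O)C=P(c1ccccc1)(c1ccccc1)c1ccccc1 | starting material
6 | (2S,4E)-2-hydroxy-N-methoxy-N,3,3-trimethyl-6-oxohept-4-enamide | CON(C)C(=O)[C@@H](O)C(C)(C)/C=C/C(C)=O | intermediate
7 | tert-butyldimethylsilyl trifluoromethanesulfonate | CC(C)(C)[Si](C)(C)OS(=O)(=O)C(F)(F)F | starting material
8 | (2S,4E)-2,6-bis(tert-butyldimethylsilyloxy)-N-methoxy-N,3,3-trimethylhepta-4,6-dienamide | CON(C)C(=O)[C@@H](O[Si](C)(C)C(C)(C)C)C(C)(C)/C=C/C(=C)O[Si](C)(C)C(C)(C)C | intermediate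
9 | (E)-pent-3-en-2-one | C/C=C/C(C)=O | starting material
10 | Diels–Alder adduct, (1R,5R,6S)-6-acetyl-5-methyl-3-silyloxycyclohex-2-enyl butanamide (2S) | CC(=O)[C@H]1[C@H](C)CC(O[Si](C)(C)C(C)(C)C)=C[C@H]1C(C)(C)[C@H](O[Si](C)(C)C(C)(C)C)C(=O)N(C)OC | intermediate
11 | dibromomethane | BrCBr | starting material
12 | isopropenyl analogue of 10, (1S,5R,6S) ring, (2S) chain | CC(=C)[C@H]1[C@H](C)CC(O[Si](C)(C)C(C)(C)C)=C[C@H]1C(C)(C)[C@H](O[Si](C)(C)C(C)(C)C)C(=O)N(C)OC | intermediate
13 | tetrabutylammonium enolate of the cyclohexanone (enolate at C1/C11) | CC(=C)[C@H]1[C@H](C)CC([O-])=C[C@H]1C(C)(C)[C@H](O[Si](C)(C)C(C)(C)C)C(=O)N(C)OC.CCCC[N+](CCCC)(CCCC)CCCC | intermediate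
14 | 2-(tert-butyldimethylsilyloxy)-3,3,5-trimethyl-4-(prop-1-en-2-yl)hexahydroindene-1,7-dione (enol form) | O=C1C[C@@H](C)[C@H](C(C)=C)[C@@H]2C(C)(C)[C@H](O[Si](C)(C)C(C)(C)C)C(O)=C12 | intermediate
15 | 2-hydroxy-3,3,5-trimethyl-4-(prop-1-en-2-yl)hexahydroindene-1,7-dione (enol form) | O=C1C[C@@H](C)[C@H](C(C)=C)[C@@H]2C(C)(C)[C@H](O)C(O)=C12 | intermediate
16 | 1,3-dichloro-1,1,3,3-tetraisopropyldisiloxane | CC(C)[Si](Cl)(C(C)C)O[Si](Cl)(C(C)C)C(C)C | starting material
17 | disiloxane-bridged enol ether of 15 (O7–Si–O–Si–O8, C8=C11–C1=O) | O=C1C[C@@H](C)[C@H](C(C)=C)[C@@H]2C(C)(C)[C@@H]3O[Si](C(C)C)(C(C)C)O[Si](C(C)C)(C(C)C)OC3=C12 | intermediate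
18 | photoadduct, bicyclo[2.2.0]hexane (new bonds C8–C9 and C10–C11), disiloxane intact | O=C1C[C@@H](C)[C@@H]2[C@@]3(C)C[C@@]45O[Si](C(C)C)(C(C)C)O[Si](C(C)C)(C(C)C)O[C@H]4C(C)(C)[C@@H]2[C@@]135 | intermediate
19 | cyclobutanediol (C7–OH, C8–OH) from 18 | O=C1C[C@@H](C)[C@@H]2[C@@]3(C)C[C@@]4(O)[C@@H](O)C(C)(C)[C@@H]2[C@@]134 | intermediate
20 | 7-hydroxy tricyclic 1,8-diketone | O=C1[C@@H](O)C(C)(C)[C@@H]2[C@H]3C(=O)C[C@@H](C)[C@@H]2[C@@]3(C)C1 | intermediate
21 | triethylsilyl trifluoromethanesulfonate | CC[Si](CC)(CC)OS(=O)(=O)C(F)(F)F | starting material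
22 | 7-(triethylsilyloxy) tricyclic 1,8-diketone | O=C1[C@@H](O[Si](CC)(CC)CC)C(C)(C)[C@@H]2[C@H]3C(=O)C[C@@H](C)[C@@H]2[C@@]3(C)C1 | intermediate
23 | 7-(triethylsilyloxy) 2-en-1-one 8-ketone | O=C1[C@@H](O[Si](CC)(CC)CC)C(C)(C)[C@@H]2[C@H]3C(=O)C=C(C)[C@@H]2[C@@]3(C)C1 | intermediate
24 | 3-chloroperoxybenzoic acid | O=C(OO)c1cccc(Cl)c1 | starting material
25 | C8=C9 tert-butyldimethylsilyl enol ether of 23 | CC(C)(C)[Si](C)(C)OC=1[C@@H](O[Si](CC)(CC)CC)C(C)(C)[C@@H]2[C@H]3C(=O)C=C(C)[C@@H]2[C@@]3(C)C=1 | intermediate
26 | 9-(tert-butyldimethylsilyloxy)-7-(triethylsilyloxy) 2-en-1-one 8-ketone | O=C1[C@@H](O[Si](CC)(CC)CC)C(C)(C)[C@@H]2[C@H]3C(=O)C=C(C)[C@@H]2[C@@]3(C)[C@@H]1O[Si](C)(C)C(C)(C)C | intermediate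
27 | 7-hydroxy-9-(tert-butyldimethylsilyloxy) 2-en-1-one 8-ketone | O=C1[C@@H](O)C(C)(C)[C@@H]2[C@H]3C(=O)C=C(C)[C@@H]2[C@@]3(C)[C@@H]1O[Si](C)(C)C(C)(C)C | intermediate
28 | 7,8-dihydroxy-9-(tert-butyldimethylsilyloxy) 2-en-1-one | O[C@@H]1[C@@H](O)C(C)(C)[C@@H]2[C@H]3C(=O)C=C(C)[C@@H]2[C@@]3(C)[C@@H]1O[Si](C)(C)C(C)(C)C | intermediate
29 | angelic acid, (Z)-2-methylbut-2-enoic acid | C/C=C(/C)C(=O)O | starting material
30 | 7,8-di-O-angeloyl-9-O-(tert-butyldimethylsilyl) 2-en-1-one | C/C=C(/C)C(=O)O[C@@H]1[C@@H](OC(=O)/C(C)=C\C)C(C)(C)[C@@H]2[C@H]3C(=O)C=C(C)[C@@H]2[C@@]3(C)[C@@H]1O[Si](C)(C)C(C)(C)C | intermediate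
31 | CNP0256888.1 | C/C=C(/C)C(=O)O[C@@H]1[C@@H](OC(=O)/C(C)=C\C)C(C)(C)[C@@H]2[C@H]3C(=O)C=C(C)[C@@H]2[C@@]3(C)[C@@H]1O | target

**Totals and risks**
Total step count: 16. Longest linear sequence: 16 steps (from (S)-pantolactone).

Step 9. Two processes may defeat it. The excited enone may close 1,5 instead of 1,6. More likely, the ionic opening of the cyclobutanol may stall, because the C8–C11 bond lies nearly in the nodal plane of the C1 carbonyl and the carbanion at the bridgehead C11 gains no enolate stabilization; the alkoxide may then wander into silyl transfer or α-ketol isomerization. The fallback covers the second process and replaces the ionic opening by alkoxy-radical β-scission, which needs no overlap with C1=O. It sets out from 17: irradiation as in step 9 with isolation of photoadduct 18, buffered desilylation (Bu4NF/AcOH) to the isolated cyclobutanediol 19, selective silylation of the secondary hydroxyl (Et3SiCl, imidazole) to the tertiary cyclobutanol F1, generation of the alkoxy radical (PhI(OAc)2, I2, visible light) with scission of C8–C11 and iodine capture at C11 to give the α-iodo diketone F2, and removal of iodine (Bu3SnH, AIBN). It comes back to the route at 22.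

Step 5. The catalyst may fail to discriminate the diene faces (neopentyl diene terminus, two Lewis-basic sites in 8), or the reaction may run stepwise (Mukaiyama–Michael) and erode the endo relationship. The fallback gives up reagent control and uses the pantolactone stereocentre for separation. It sets out from 8: thermal Diels–Alder reaction with 9 (toluene, 130 °C, sealed tube) gives 10 together with its facial diastereomer F3; the mixture is taken through the conditions of steps 6 and 7, where the isopropenyl compound F4 accompanies 12 and the bicyclic diketone F5 accompanies 15. The rigid diketones 15 and F5, which differ in the relation of the C7 hydroxyl to C4, are separated by chromatography, and the route is rejoined at 15.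

Step 15. The activated angeloyl group may isomerize to the tigloyl group, and acylation of the neopentylic C7 hydroxyl may stay incomplete. The fallback builds the Z-enoates on the substrate instead of transferring them. It sets out from 28: esterification of both hydroxyls with 2-[bis(2,2,2-trifluoroethoxy)phosphoryl]propanoic acid (DCC, DMAP) gives the bis-phosphonate F6, and Still–Gennari olefination (KN(SiMe3)2, 18-crown-6, acetaldehyde, THF, −78 °C) forms both (Z)-2-methylbut-2-enoates. It comes back to the route at 30.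

**Further compounds**
F1 | step 9 | tertiary cyclobutanol with 7-O-triethylsilyl ether (from 19) | O=C1C[C@@H](C)[C@@H]2[C@@]3(C)C[C@@]4(O)[C@@H](O[Si](CC)(CC)CC)C(C)(C)[C@@H]2[C@@]134
F2 | step 9 | 11-iodo-7-(triethylsilyloxy) tricyclic 1,8-diketone | O=C1[C@@H](O[Si](CC)(CC)CC)C(C)(C)[C@@H]2[C@@]3(I)C(=O)C[C@@H](C)[C@@H]2[C@@]3(C)C1
F3 | step 5 | facial diastereomer of 10 (ring centres inverted, C7 unchanged) | CC(=O)[C@@H]1[C@@H](C)CC(O[Si](C)(C)C(C)(C)C)=C[C@@H]1C(C)(C)[C@H](O[Si](C)(C)C(C)(C)C)C(=O)N(C)OC
F4 | step 5 | facial diastereomer of 12 | CC(=C)[C@@H]1[C@@H](C)CC(O[Si](C)(C)C(C)(C)C)=C[C@@H]1C(C)(C)[C@H](O[Si](C)(C)C(C)(C)C)C(=O)N(C)OC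
F5 | step 5 | diastereomer of 15 (hydroxyl trans to the C3a–C4 ring bond) | O=C1C[C@H](C)[C@@H](C(C)=C)[C@H]2C(C)(C)[C@H](O)C(O)=C12
F6 | step 15 | 7,8-bis{2-[bis(2,2,2-trifluoroethoxy)phosphoryl]propanoate} of 28 | CC(C(=O)O[C@@H]1[C@@H](OC(=O)C(C)P(=O)(OCC(F)(F)F)OCC(F)(F)F)C(C)(C)[C@@H]2[C@H]3C(=O)C=C(C)[C@@H]2[C@@]3(C)[C@@H]1O[Si](C)(C)C(C)(C)C)P(=O)(OCC(F)(F)F)OCC(F)(F)F
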